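## Retrosynthetic overview

1. Target 12 is an ent-labdane (5R,9R,10R, antipodal to the sclareol series) with C16H2–O-acyl cis to C15O2H (13Z). It is the O16-isobutyrylated, ring-opened form of butenolide 10, so the ester O–acyl bond and the lactone acyl–O bond are disconnected first.
2. The butenolide ring of 10 comes from 3-alkylfuran 7 by a [4+2] cycloaddition of singlet oxygen (endoperoxide 8, then hydroxybutenolide 9). This step fixes C15 as the carboxyl carbon, C16 as CH2O and the Z geometry.
3. Furan 7 comes from furan diol 5 by deoxygenation at C3 and C19. Diol 5 comes from andrographolide 1 by SN2′ reductive loss of O14 and butenolide-to-furan reduction.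
4. Ring order: rings A and B, with C5, C9, C10 and the 8(17)-methylene, are bought in 1. The furan ring forms in step 3, the trioxabicycle and butenolide ring in step 6, and that ring is opened in step 7.

Assumption: andrographolide (bulk extract of Andrographis paniculata) is taken as the purchased chiral starting material; labdane numbering is used throughout.

## Route

Step 1
Reactants: 1 andrographolide
Product: 2 3,14,19-tri-O-acetylandrographolide
Conditions: Ac2O, pyridine, DMAP (cat.), CH2Cl2, 0 °C to rt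
Reagents that add atoms: acetic anhydride, CC(=O)OC(C)=O
Why: Exhaustive DMAP-catalysed O-acetylation (nucleophilic acyl substitution) turns the allylic 14-OH into a leaving group and masks 3-OH and 19-OH, with no stereocentre touched.

Step 2
Reactants: 2 3,14,19-tri-O-acetylandrographolide
Product: 3 3,19-di-O-acetyl-14-deoxyandrographolide
Conditions: NaBH4 (1 equiv), THF/EtOH, −20 to 0 °C
Reagents that add atoms: none
Why: Conjugate hydride addition at C12 of the α-alkylidene lactone followed by E1cB loss of the 14-acetate (an SN2′-type reductive transposition) gives the endocyclic butenolide, so C14 becomes sp2 while the isolated 8(17)-alkene, the acetates and C5/C9/C10 are untouched.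

Step 3
Reactants: 3 3,19-di-O-acetyl-14-deoxyandrographolide
Product: 5 furan diol 15,16-epoxy-ent-labda-8(17),13(16),14-triene-3,19-diol, via lactol 4 (not isolated)
Conditions: i-Bu2AlH (5 equiv), CH2Cl2, −78 °C; MeOH quench; then 1 M HCl, THF, 0 °C
Reagents that add atoms: none
Why: i-Bu2AlH half-reduces the lactone to lactol 4 and cleaves both acetates through their aluminium hemiacetals, and the acid work-up drives aromatising dehydration to the 3-alkylfuran (butenolide-to-furan reduction) without creating a stereocentre.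

Step 4
Reactants: 5 furan diol 15,16-epoxy-ent-labda-8(17),13(16),14-triene-3,19-diol
Product: 6 3,19-bis(S-methyl xanthate) of 5
Conditions: NaH, imidazole (cat.), THF, 0 °C to rt; CS2; then MeI
Reagents that add atoms: carbon disulfide, S=C=S; iodomethane, CI
Why: Both alkoxides add to CS2 and are S-methylated (xanthate formation, the Barton–McCombie precursor), while furan and alkene are inert to base and the configuration is unchanged.

Step 5
Reactants: 6 3,19-bis(S-methyl xanthate) of 5
Product: 7 15,16-epoxy-ent-labda-8(17),13(16),14-triene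
Conditions: Bu3SnH (6 equiv), AIBN (portionwise), xylene, 140 °C
Reagents that add atoms: none
Why: Double Barton–McCombie radical deoxygenation (stannyl radical adds to C=S, β-scission, H transfer) replaces both C–O bonds by C–H, so C4 becomes the gem-dimethyl carbon and C3 a CH2, while C5, C9 and C10 are remote from the radical sites.

Step 6
Reactants: 7 15,16-epoxy-ent-labda-8(17),13(16),14-triene
Product: 10 ent-labda-8(17),13-dien-15,16-olide, via furan endoperoxide 8 (not isolated), via 16-hydroxybutenolide 9 (not isolated)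
Conditions: O2, hν, tetraphenylporphyrin (cat.), i-Pr2NEt, CH2Cl2, −78 °C; then NaBH4, EtOH, 0 °C; 1 M HCl
Reagents that add atoms: oxygen, O=O
Why: Singlet oxygen adds across C15/C16 of the furan in a [4+2] cycloaddition (far faster than an ene reaction of the 1,1-disubstituted alkene), i-Pr2NEt removes the less hindered C15–H of 8 (Kornblum–DeLaMare rearrangement) so that C15 becomes the carbonyl and C16 the hemiacetal of 9, and NaBH4 reduces the masked C16 aldehyde so that the cis hydroxy acid closes to butenolide 10 on acidification, the C16 epimers of 9 converging.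

Step 7
Reactants: 10 ent-labda-8(17),13-dien-15,16-olide
Product: 12 16-isobutyryloxy-ent-labda-8(17),13Z-dien-15-oic acid (CNP0269104.1), via potassium hydroxy-carboxylate 11 (not isolated)
Conditions: KOH (1.05 equiv), THF/H2O, 0 °C to rt; evaporate, toluene azeotrope; KN(SiMe3)2 (1.1 equiv), THF/DMF, −78 °C; i-PrCOCl (1.2 equiv), −78 to −30 °C; dilute HCl to pH 3
Reagents that add atoms: potassium hydroxide, [K+].[OH-]; 2-methylpropanoyl chloride, CC(C)C(Cl)=O
Why: Saponification (acyl–oxygen cleavage) opens the lactone with the ring-defined Z geometry intact, the derived alkoxide is far more nucleophilic than the carboxylate and is acylated selectively (alkoxide O-acylation), after which relactonisation is impossible and mild acidification frees the acid without touching any stereocentre.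

## Compound list

1 | andrographolide, (3E,4S)-3-{2-[(1R,4aS,5R,6R,8aS)-6-hydroxy-5-(hydroxymethyl)-5,8a-dimethyl-2-methylidenedecahydronaphthalen-1-yl]ethylidene}-4-hydroxyoxolan-2-one | C=C1CC[C@@H]2[C@](C)(CO)[C@H](O)CC[C@@]2(C)[C@@H]1C/C=C3/C(=O)OC[C@H]3O | starting material
2 | 3,14,19-tri-O-acetylandrographolide (configuration as in 1) | C=C1CC[C@@H]2[C@](C)(COC(C)=O)[C@H](OC(C)=O)CC[C@@]2(C)[C@@H]1C/C=C3/C(=O)OC[C@H]3OC(C)=O | intermediate
3 | 3,19-di-O-acetyl-14-deoxyandrographolide (13-ene butenolide with C16 carbonyl on C13; ring A and decalin as in 1) | C=C1CC[C@@H]2[C@](C)(COC(C)=O)[C@H](OC(C)=O)CC[C@@]2(C)[C@@H]1CCC3=CCOC3=O | intermediate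
4 | lactol, 16-hydroxy-15,16-epoxy-ent-labda-8(17),13-diene-3,19-diol (C16 epimers) | C=C1CC[C@@H]2[C@](C)(CO)[C@H](O)CC[C@@]2(C)[C@@H]1CCC3=CCOC3O | intermediate (not isolated)
5 | furan diol, 15,16-epoxy-ent-labda-8(17),13(16),14-triene-3,19-diol (3-substituted furan; ring A and decalin as in 1) | C=C1CC[C@@H]2[C@](C)(CO)[C@H](O)CC[C@@]2(C)[C@@H]1CCc3ccoc3 | intermediate
6 | 3,19-bis(S-methyl xanthate) of 5 | C=C1CC[C@@H]2[C@](C)(COC(=S)SC)[C@H](OC(=S)SC)CC[C@@]2(C)[C@@H]1CCc3ccoc3 | intermediate
7 | 15,16-epoxy-ent-labda-8(17),13(16),14-triene, 3-{2-[(1R,4aR,8aR)-5,5,8a-trimethyl-2-methylidenedecahydronaphthalen-1-yl]ethyl}furan | C=C1CC[C@@H]2C(C)(C)CCC[C@@]2(C)[C@@H]1CCc3ccoc3 | intermediate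
8 | furan endoperoxide, 2,3,7-trioxabicyclo[2.2.1]hept-5-ene carrying the decalinylethyl chain on C5 (bridgehead epimers) | C=C1CC[C@@H]2C(C)(C)CCC[C@@]2(C)[C@@H]1CCC3=CC4OOC3O4 | intermediate (not isolated)
9 | 16-hydroxy-ent-labda-8(17),13-dien-15,16-olide (C16 epimers) | C=C1CC[C@@H]2C(C)(C)CCC[C@@]2(C)[C@@H]1CCC3=CC(=O)OC3O | intermediate (not isolated)
10 | ent-labda-8(17),13-dien-15,16-olide, 4-{2-[(1R,4aR,8aR)-5,5,8a-trimethyl-2-methylidenedecahydronaphthalen-1-yl]ethyl}furan-2(5H)-one | C=C1CC[C@@H]2C(C)(C)CCC[C@@]2(C)[C@@H]1CCC3=CC(=O)OC3 | intermediate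
11 | potassium (2Z)-4-hydroxy-3-{2-[(1R,4aR,8aR)-5,5,8a-trimethyl-2-methylidenedecahydronaphthalen-1-yl]ethyl}but-2-enoate | C=C1CC[C@@H]2C(C)(C)CCC[C@@]2(C)[C@@H]1CC/C(=C/C(=O)[O-])CO.[K+] | intermediate (not isolated)
12 | (2Z)-4-(2-methylpropanoyloxy)-3-{2-[(1R,4aR,8aR)-5,5,8a-trimethyl-2-methylidenedecahydronaphthalen-1-yl]ethyl}but-2-enoic acid (CNP0269104.1) | C=C1CC[C@@H]2C(C)(C)CCC[C@@]2(C)[C@@H]1CC/C(=C/C(=O)O)COC(=O)C(C)C | target

## Step count and risks

Total step count: 7. Longest linear sequence: 7 steps (1 to 12).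

**Step 5 (double Barton–McCombie).** The primary neopentyl C19 xanthate fragments slowly, and the C3 radical can attack the neighbouring thiocarbonyl. The fallback replaces the radical chemistry by ionic and hydrazone chemistry; it sets out from 5 and comes back at 7. Selective tosylation of the primary 19-OH (TsCl, pyridine, 0 °C) gives the 19-O-tosylate F1. NaI and Zn in DMF at 110 °C convert it through the 19-iodide F2 into the 19-deoxy-3-ol F3. Dess–Martin periodinane gives the 3-ketone F4. Wolff–Kishner reduction (N2H4·H2O, KOH, diethylene glycol, 130 then 200 °C) through the hydrazone F5 delivers 7.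

**Step 7 (one-pot opening and O-acylation).** Any carboxyl activation before the alkoxide is capped returns butenolide 10. The fallback sets out from 10 and comes back at 12, keeping C15 at the alcohol level until O16 is acylated. i-Bu2AlH (CH2Cl2, −78 to 0 °C) gives the (13Z)-15,16-diol F6. TBDPSCl and imidazole at −40 °C silylate the less hindered 15-OH to give the silyl ether F7. i-PrCOCl and pyridine give the 16-isobutyrate F8. HF·pyridine in THF frees the 15-alcohol F9. MnO2 gives the (Z)-enal F10, and NaClO2, NaH2PO4 and 2-methyl-2-butene in t-BuOH/H2O give 12.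

**Step 2 (hydride SN2′ transposition).** Over-reduction of the butenolide or 1,2-attack on the lactone is possible. The fallback uses an allylic diazene rearrangement; it sets out from 1 and comes back at 5. 2,2-Dimethoxypropane and PPTS give the 3,19-acetonide F11. Mitsunobu reaction of the 14-OH with 2-nitrobenzenesulfonylhydrazide (PPh3, DEAD, THF, −30 °C to rt) gives, with inversion, the sulfonylhydrazine F12. F12 loses sulfinic acid to the monoalkyl diazene F13, which expels N2 in a retro-ene shift that places H on C12 and the alkene at C13=C14, giving the 14-deoxy acetonide F14. i-Bu2AlH at −78 °C gives the lactol acetonide F15, and 1 M HCl in THF dehydrates it to the furan and cleaves the acetonide, giving 5.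

## Further compounds

F1 | step 5 | 19-O-(4-methylbenzenesulfonyl) derivative of furan diol 5 | C=C1CC[C@@H]2[C@](C)(COS(=O)(=O)c3ccc(C)cc3)[C@H](O)CC[C@@]2(C)[C@@H]1CCc4ccoc4
F2 | step 5 | 19-iodo-15,16-epoxy-ent-labda-8(17),13(16),14-trien-3-ol | C=C1CC[C@@H]2[C@](C)(CI)[C@H](O)CC[C@@]2(C)[C@@H]1CCc3ccoc3
F3 | step 5 | 15,16-epoxy-ent-labda-8(17),13(16),14-trien-3-ol | C=C1CC[C@@H]2C(C)(C)[C@H](O)CC[C@@]2(C)[C@@H]1CCc3ccoc3
F4 | step 5 | 15,16-epoxy-ent-labda-8(17),13(16),14-trien-3-one | C=C1CC[C@@H]2C(C)(C)C(=O)CC[C@@]2(C)[C@@H]1CCc3ccoc3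
F5 | step 5 | hydrazone of F4 | C=C1CC[C@@H]2C(C)(C)C(=NN)CC[C@@]2(C)[C@@H]1CCc3ccoc3
F6 | step 7 | (13Z)-ent-labda-8(17),13-diene-15,16-diol | C=C1CC[C@@H]2C(C)(C)CCC[C@@]2(C)[C@@H]1CC/C(=C/CO)CO
F7 | step 7 | 15-O-(tert-butyldiphenylsilyl) ether of F6 | C=C1CC[C@@H]2C(C)(C)CCC[C@@]2(C)[C@@H]1CC/C(=C/CO[Si](c3ccccc3)(c3ccccc3)C(C)(C)C)CO
F8 | step 7 | 15-O-(tert-butyldiphenylsilyl) 16-O-isobutyryl derivative of F6 | C=C1CC[C@@H]2C(C)(C)CCC[C@@]2(C)[C@@H]1CC/C(=C/CO[Si](c3ccccc3)(c3ccccc3)C(C)(C)C)COC(=O)C(C)C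
F9 | step 7 | (13Z)-16-isobutyryloxy-ent-labda-8(17),13-dien-15-ol | C=C1CC[C@@H]2C(C)(C)CCC[C@@]2(C)[C@@H]1CC/C(=C/CO)COC(=O)C(C)C
F10 | step 7 | (13Z)-16-isobutyryloxy-ent-labda-8(17),13-dien-15-al | C=C1CC[C@@H]2C(C)(C)CCC[C@@]2(C)[C@@H]1CC/C(=C/C=O)COC(=O)C(C)C
F11 | step 2 | 3,19-O-isopropylideneandrographolide | C=C1CC[C@@H]2[C@]3(C)COC(C)(C)O[C@@H]3CC[C@@]2(C)[C@@H]1C/C=C4/C(=O)OC[C@H]4O
F12 | step 2 | C14 N-(2-nitrophenylsulfonyl)hydrazine adduct of F11 (C14 inverted) | C=C1CC[C@@H]2[C@]3(C)COC(C)(C)O[C@@H]3CC[C@@]2(C)[C@@H]1C/C=C4/C(=O)OC[C@@H]4N(N)S(=O)(=O)c5ccccc5[N+](=O)[O-]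
F13 | step 2 | C14 monoalkyl diazene derived from F12 | C=C1CC[C@@H]2[C@]3(C)COC(C)(C)O[C@@H]3CC[C@@]2(C)[C@@H]1C/C=C4/C(=O)OC[C@@H]4N=N
F14 | step 2 | 14-deoxy-3,19-O-isopropylideneandrographolide | C=C1CC[C@@H]2[C@]3(C)COC(C)(C)O[C@@H]3CC[C@@]2(C)[C@@H]1CCC4=CCOC4=O
F15 | step 2 | 16-lactol of F14 (C16 epimers) | C=C1CC[C@@H]2[C@]3(C)COC(C)(C)O[C@@H]3CC[C@@]2(C)[C@@H]1CCC4=CCOC4O
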